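The heneicosanoyl chain is cut at C5–C6 (C1 = ester carbonyl). The plan exploits that both atoms are plain CH2 members of the unbranched C2–C20 run, remote from the ester C1 and from the phenyl ring, so each can be a primary radical born by anodic loss of CO2. Adipic acid 1 and 2-phenylethanol 2 give half-ester 3, which already holds C1–C5 and the complete alkoxy part; heptadecanoic acid 4 supplies C6–C21. A crossed Kolbe electrolysis of 3 and 4, each one carbon longer than its share of the product, forms the bond, expels both activating groups as gas and delivers the finished ester with no later adjustment.

Key step: step 2

Remark: the target has no stereocentre and no double-bond geometry. The SMILES therefore describes one achiral compound, and no step has to control configuration.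

Step 1
Reactants: 1 adipic acid (hexanedioic acid); 2 2-phenylethanol
Product: 3 6-oxo-6-(2-phenylethoxy)hexanoic acid (mono-2-phenylethyl adipate)
Conditions: 1 (3 equiv), 2 (1 equiv), TsOH·H2O (5 mol%), toluene, reflux, Dean–Stark; cool, filter off excess 1; extract into aq NaHCO3, acidify, extract with EtOAc
Reagents that add atoms: none
Why: Fischer esterification with azeotropic water removal; the excess of the symmetrical diacid biases the statistical distribution towards the mono-ester, unreacted 1 crystallises from cold toluene, and only 3 is both toluene-soluble and hydrogencarbonate-extractable, so it should be obtained without chromatography.

Step 2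
Reactants: 3 6-oxo-6-(2-phenylethoxy)hexanoic acid; 4 heptadecanoic acid
Product: 7 2-phenylethyl heneicosanoate, via hexadecyl radical 5 (not isolated), via 5-oxo-5-(2-phenylethoxy)pentyl radical 6 (not isolated)
Conditions: 3 (3.5 equiv), 4 (1 equiv), Me4NOH·5H2O (ca. 0.3–0.5 equiv per CO2H), acetone, undivided cell, RVC | RVC, rapid alternating polarity (square wave, ca. 6 V, ca. 50 ms pulses), rt to 35 °C, stopped when 4 is nearly consumed; silica, hexane → hexane/EtOAc
Reagents that add atoms: none
Why: Crossed Kolbe electrolysis: the carboxylates of 3 and 4 are each oxidised by one electron at the momentary anode, the acyloxy radicals lose CO2, and the primary radicals 5 and 6, born side by side at high local concentration in the electrode layer, combine to the C5–C6 bond while the carboxyl protons are reduced to hydrogen at the counter-electrode. The closest known reaction type is the anodic chain extension of a fatty acid with an alkyl hydrogen adipate, and the alternating-polarity form on carbon electrodes is a known variant for homo- and hetero-Kolbe coupling of functionalised acids. No ring is closed and no stereocentre is formed. Radical combination has to win over a second electron transfer (Hofer–Moest path), which is secured because C5 and C6 are unbranched primary carbons without an α-donor, the ester carbonyl C1 lies four bonds from C5, and the phenyl ring is too remote for cyclisation or fast hydrogen transfer. Cross- over homo-coupling can only be statistical, so cheap 3 is used in excess to channel radical 5 into 7, and the two symmetrical dimers (a hydrocarbon, a diester) should separate from monoester 7 by polarity on silica. Acetone instead of an alcohol excludes ester exchange at the phenethyl ester, free acid and evolved CO2 keep the medium buffered, and the short pulses limit over-oxidation of the arene and fouling of the electrodes by the waxy products.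

Compound list
1 | adipic acid (hexanedioic acid) | OC(=O)CCCCC(=O)O | starting material
2 | 2-phenylethanol | OCCc1ccccc1 | starting material
3 | 6-oxo-6-(2-phenylethoxy)hexanoic acid (mono-2-phenylethyl adipate) | OC(=O)CCCCC(=O)OCCc1ccccc1 | intermediate
4 | heptadecanoic acid | CCCCCCCCCCCCCCCCC(=O)O | starting material
5 | hexadecyl radical | CCCCCCCCCCCCCCC[CH2] | intermediate
6 | 5-oxo-5-(2-phenylethoxy)pentyl radical | [CH2]CCCC(=O)OCCc1ccccc1 | intermediate
7 | 2-phenylethyl heneicosanoate | CCCCCCCCCCCCCCCCCCCCC(=O)OCCc1ccccc1 | target

Total step count: 2
Longest linear sequence: 2

Steps most likely to fail (the route has only two steps, so both are ranked):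

1. Step 2.
   - **Risk:** Each radical may couple with its own kind, which consumes material statistically. Radicals may also be lost by disproportionation or by a second oxidation to cations. Waxy deposits may passivate the electrodes, and the phenyl ring may be attacked anodically.
   - **Fallback:** This sets out from 2 and comes back to the route at 7. It replaces radical–radical pairing by a polar, fixed-partner coupling at the same C5–C6 bond. Compound 2 is esterified with purchased 5-bromopentanoic acid (TsOH cat., toluene, Dean–Stark) to 2-phenylethyl 5-bromopentanoate F1. Purchased 1-bromohexadecane is converted with Mg turnings in THF into hexadecylmagnesium bromide F2. F2 is added slowly to F1 in THF/NMP with Li2CuCl4 (3 mol%) at 0–20 °C (Kochi-type copper-catalysed alkyl–alkyl coupling). Under these conditions, displacement of the primary bromide should outrun addition to the ester and give 7.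

2. Step 1.
   - **Risk:** The half-ester dissolves in toluene better than the diacid does, so it may be esterified a second time. Material may also be lost to emulsions in the pH-controlled extraction.
   - **Fallback:** This sets out from 2 and comes back to the route at 3. It replaces statistical differentiation by two orthogonal ester groups. Compound 2 is coupled with purchased 6-tert-butoxy-6-oxohexanoic acid (DCC, DMAP cat., CH2Cl2, 0 °C to rt, Steglich esterification) to tert-butyl 2-phenylethyl hexanedioate F3. TFA/CH2Cl2 at rt should then cleave only the tert-butyl ester, through its tertiary cation, and give 3.

Further compounds
F1 | step 2 | 2-phenylethyl 5-bromopentanoate | BrCCCCC(=O)OCCc1ccccc1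
F2 | step 2 | hexadecylmagnesium bromide | CCCCCCCCCCCCCCCC[Mg]Br
F3 | step 1 | tert-butyl 2-phenylethyl hexanedioate | CC(C)(C)OC(=O)CCCCC(=O)OCCc1ccccc1
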